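# Synthesis plan for CNP0448476.4: tropone by radical one-carbon ring expansion of a benzenoid spirodihydrobenzofuran

## The problem

- **Connectivity.** The target joins a fully substituted tropone to a pentasubstituted cyclohexane through a spiro dihydrofuran. The numbering used below is: cyclohexane C5–C10, with C9 the spiro carbon; propanoic acid chain C1–C3 on C10; carbinol carbon C4 on C5; dihydrofuran CH2 C11; tropone C1'–C7' (ester on C1', carbonyl C2', methyls on C3' and C6', ether oxygen on C4', C11 on C5', the only ring hydrogen on C7').
- **Stereocentres.** There are four (C5, C8, C9, C10). C8, C9 and C10 are contiguous, and C9 (oxygen-bearing) and C10 (all-carbon) are both fully substituted.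
- **Relative configuration.** The C5 side chain, the C10 methyl, C11 and the C8 methyl lie on one face; the C9 oxygen and the acid chain lie on the other. The C8 and C10 methyls are therefore 1,3-syn-diaxial, so C8 is the less stable epimer and has to be set kinetically at a centre that cannot later equilibrate.
- **Which centre controls which.** C5 can come from the chiral pool and direct alkylation at C10 to the opposite face. The axial C10 methyl then differentiates the two faces at C9 and C8.
- **Sensitive groups.** The C4 tertiary carbinol ionises under acid and sits where it could capture a C9 cation. The acid can lactonise. The tropone, with its vinylogous ester and methyl ester, does not tolerate strong nucleophiles. This argues against a cationic spirocyclisation and for making the seven-membered ring late.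
- **Enabling feature.** Removing C7' from the tropone leaves exactly the ring of methyl 2,4-dihydroxy-3,6-dimethylbenzoate (4-OH becomes the ether oxygen, 2-OH the tropone carbonyl, C5 carries C11). A benzenoid spirodihydrobenzofuran is thus the one-carbon-smaller precursor, its free phenol is para to C5', and a CHCl2 group placed on C5' lies next to the C6'=C1' alkene that is activated by both ketone and ester.

## Retrosynthesis

**End game (24 from 22 from 21).** The acid of 24 is traced back to the primary alcohol of diol 22 (through aldehyde 23), and both hydroxyls of 22 to the silyl ethers of 21. A tert-butyl ester at C3 would need acid for its removal next to the tertiary carbinol, and a simple alkyl ester would not pass the aqueous hydroxide of the carbene step. A silyl-protected alcohol is indifferent to base, carbenoids, hydrogenation and tin radicals and comes directly from an allyl group. The forward steps only have to tell a primary from a tertiary alcohol.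

**Key cut (21 from 20).** The C7'–C6' bond of the tropone is cut and C7' is returned to C5' as a dichloromethyl group, giving the cross-conjugated cyclohexadienone 20. This removes the seven-membered ring and leaves a compound one step from a phenol. Oxyallyl or vinylcyclopropane cycloadditions would build the ring from acyclic pieces, but they deliver it at a lower oxidation level and leave the spiro ether still to be made. The forward reaction must move the one-carbon unit toward C6' and not toward C4'.

**Dichloromethyl dienone (20 from 17 and 18).** The C5'–C7' bond is cut, giving phenol 17 and chloroform 18. The phenolate 19 of 17 is substituted at every nucleophilic carbon, so carbene attack at the para carbon gives a stable dienone instead of an aldehyde. The forward step needs para over ortho attack; the configuration created at C5' is irrelevant.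

**C8 (17 from 16).** The C8–H and C7–H bonds are cut to give cyclohexene 16. Leaving the carvone-derived alkene in place until C9 exists lets C8 be set by face-selective hydrogenation at a centre that can no longer epimerise. An α-methyl ketone would settle on the wrong, equatorial epimer.

**Spiro dihydrofuran (16 from 11 and 15).** The O4'–C9 and C5'–C11 bonds are cut to give diene 11 and quinone diazide 15. Closing a phenol onto a C9 cation under acid would put the C4 oxygen and the chain in competition. Adding a benzylic nucleophile to a C9 ketone would enter opposite the axial methyl and give the wrong C9 epimer. A carbenoid that attacks the exocyclic CH2 and delivers its oxygen on the same face puts oxygen trans to the C10 methyl, as required. The diene is used in place of a simple alkene because the allyl cation eases ring closure and the surviving alkene carries C8.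

**Quinone diazide (15 from 13 from 12).** The C5'–N bond leads back through ammonium salt 14 and nitro compound 13 to commercial methyl 2,4-dihydroxy-3,6-dimethylbenzoate 12, whose only free ring position is the one needed.

**Diene and chain (11 from 10 from 8 from 7).** The O–Si bond, the C3–O bond (through alkylborane 9) and the C9=C11 bond are cut in turn, giving enone 7. The allyl group is the most reactive three-carbon electrophile for a quaternary centre. An acrylate would be shorter, but a carvone enolate adds twice to it and gives a bicyclo[2.2.2]octanone.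

**Quaternary centre and carbinol (7 from 5 from 3 from 2 from 1).** The C10–C1 and C10–CH3 bonds are cut (through enolates 6 and 4), then the silyl ether and the C4–O bond, giving (S)-carvone 1. The carvone carbons map as C1 to C9, C2 to C8, C3 to C7, C4 to C6, C5 to C5 and C6 to C10. The enone alkene blocks the second α-carbon, and methyl-then-allyl places the chain trans to the C5 group.

## Roads not taken

**Alternative 1:** three-component conjugate addition–alkylation.
- *Cut and key step.* The C5–C4 and C10–C1 bonds are cut. Copper thiophene-2-carboxylate (CuTC, CuO2CC4H3S) with a chiral phosphoramidite adds isopropenylmagnesium bromide A3 to 2-methylcyclohex-2-en-1-one A2, and the enolate is trapped with tert-butyl acrylate A4 to give ketone A1.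
- *Merits.* Two C–C bonds and both C5 and C10 are made in one flask, with the chain already at the acid oxidation level. For this part of the molecule it is clearly shorter than the six operations spent here on steps 1–4, 6 and 7.
- *Weak points.* α-Substituted cyclohexenones are poor substrates for copper-catalysed asymmetric Grignard addition, so the absolute configuration would rest on an unproven catalyst result. Forming a quaternary centre by trapping a hindered magnesium enolate with an acrylate is also demanding. A1 lacks the C8 methyl and the C7=C8 alkene; methylation of its enolate would lead to the equatorial, wrong C8 epimer and leave no handle for the annulation. Its tert-butyl ester must finally be cleaved with acid beside the tertiary carbinol. It is also not a tropone strategy and would still need the present key step.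
- *What the chosen plan sets against the shorter fragment route.* Certain absolute configuration from 1, the C8 methyl in place from the start, and an alkene that serves as blocking group, diene partner and late C8 control.

**Alternative 2:** late tropone by oxyallyl–furan (4+3) cycloaddition.
- *Cut and key step.* The C3'–C4' and C1'–C6' bonds are cut. The oxyallyl cation from methyl 2,4-dibromo-3-oxopentanoate A7 and zinc–copper couple adds across the furan A6 to give the oxa-bridged cycloheptenone A5.
- *Merits.* All seven ring carbons and their substituents arrive together, the carbonyl is on the right carbon, and the four new stereocentres are later erased. As a way of making a seven-membered carbocycle, the (4+3) reaction class is at least as well established as a radical ring expansion on a crowded dienone.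
- *Weak points.* An unsymmetrical ester-bearing oxyallyl must pair in one sense with an unsymmetrical furan. A5 then needs bridge opening, dehydration and oxidation to reach the tropone. The ether link between C4' and the hindered tertiary C9 oxygen is still to be made on a tropone. A6 requires a carbon nucleophile to add to a C9 ketone on the face next to the axial methyl.
- *What the chosen plan sets against it.* The spiro centre is made with the correct sense on a robust benzenoid, and the step that inserts the carbon also delivers the tropone oxidation level.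

**Alternative 3:** rhodium (5+2) cycloaddition closing both rings.
- *Cut and key step.* The C5'–C4' and C3'–C2' bonds are cut. [Rh(CO)2Cl]2 opens the siloxy vinylcyclopropane of A9 and inserts the tethered ynol ether to give the dihydrofuran-fused cycloheptadiene A8.
- *Merits.* Two rings form in one step, against one ring in the chosen key step, and the tether fixes the regiochemistry. In ring-forming economy it is superior.
- *Weak points.* A9 needs a labile alkynyl ether on a hindered tertiary alkoxide and a tetrasubstituted donor–acceptor cyclopropane. Ynol ethers are unusual two-carbon partners. A8 has three sp3 ring carbons, so desilylation, oxidation and two dehydrogenations still separate it from the tropone. C9 must again be set beforehand by addition to a ketone.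
- *What the chosen plan sets against it.* A key-step substrate reached by standard arene chemistry from 12 and 1, and a product that is already aromatic.

Key step: step 13

## Route

Remark on the chemistry: 15 is drawn as its ortho-quinoid tautomer; proton transfer between O2' and O4' gives the para-quinoid form, and both lose N2 to the same carbenoid. Compound 5 is used as its C6 epimer mixture because C6 is planar again in enolate 6.

Step 1
Reactants: 1 (S)-(+)-carvone
Product: 2 (5S)-5-(2-hydroxypropan-2-yl)-2-methylcyclohex-2-en-1-one
Conditions: 50% aq. H2SO4, 0 °C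
Reagents that add atoms: water, O
Why: Acid-catalysed Markovnikov hydration of the 1,1-disubstituted alkene through the tertiary cation; the electron-poor ring alkene is not protonated and C5 is untouched.

Step 2
Reactants: 2 (5S)-5-(2-hydroxypropan-2-yl)-2-methylcyclohex-2-en-1-one
Product: 3 (5S)-2-methyl-5-[2-(triethylsilyloxy)propan-2-yl]cyclohex-2-en-1-one
Conditions: Et3SiOTf, 2,6-lutidine, CH2Cl2, −78 to 0 °C
Reagents that add atoms: triethylsilyl trifluoromethanesulfonate, CC[Si](CC)(CC)OS(=O)(=O)C(F)(F)F
Why: Silylation of a tertiary alcohol with a silyl triflate and a hindered base; the ether tolerates amide bases, ylides, boranes, hydroxide, carbenoids and tin radicals and enlarges the C5 group that directs the alkylations.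

Step 3
Reactants: 3 (5S)-2-methyl-5-[2-(triethylsilyloxy)propan-2-yl]cyclohex-2-en-1-one
Product: 5 (5S,6R)-2,6-dimethyl-5-[2-(triethylsilyloxy)propan-2-yl]cyclohex-2-en-1-one, via lithium dienolate 4 (not isolated)
Conditions: LiN(i-Pr)2, THF, −78 °C; MeI, −78 to −20 °C
Reagents that add atoms: iodomethane, CI; lithium diisopropylamide (lithium of 4 only), [Li+].CC(C)[N-]C(C)C
Why: Kinetic deprotonation at the α'-CH2 gives the cross-conjugated enolate, which is methylated mainly anti to the C5 group (enolate alkylation, standard for carvone); the minor 6S epimer is carried along because C6 becomes planar again in step 4.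

Step 4
Reactants: 5 (5S,6R)-2,6-dimethyl-5-[2-(triethylsilyloxy)propan-2-yl]cyclohex-2-en-1-one
Product: 7 (5S,6R)-2,6-dimethyl-6-(prop-2-en-1-yl)-5-[2-(triethylsilyloxy)propan-2-yl]cyclohex-2-en-1-one, via lithium enolate 6 (not isolated)
Conditions: LiN(i-Pr)2, THF, −78 to 0 °C; DMPU, allyl bromide, −78 °C to rt
Reagents that add atoms: allyl bromide, C=CCBr; lithium diisopropylamide (lithium of 6 only), [Li+].CC(C)[N-]C(C)C
Why: Alkylation of the tetrasubstituted enolate with a reactive allylic halide; the electrophile enters anti to the bulky C5 group, so the methyl ends cis and the three-carbon chain trans to it, which sets the quaternary centre C10 of the target, while the ring alkene blocks the other α-carbon.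

Step 5
Reactants: 7 (5S,6R)-2,6-dimethyl-6-(prop-2-en-1-yl)-5-[2-(triethylsilyloxy)propan-2-yl]cyclohex-2-en-1-one
Product: 8 (4S,5R)-1,5-dimethyl-6-methylidene-5-(prop-2-en-1-yl)-4-[2-(triethylsilyloxy)propan-2-yl]cyclohex-1-ene
Conditions: Ph3PCH3Br, KOt-Bu, toluene, 90 °C
Reagents that add atoms: methyltriphenylphosphonium bromide, [Br-].C[P+](c1ccccc1)(c1ccccc1)c1ccccc1
Why: Wittig methylenation of a hindered enone with no epimerisable α-centre, under the salt-free, heated conditions used for 2,6,6-trisubstituted cyclohexenones; it installs C11 as the terminus of an exocyclic 1,3-diene.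

Step 6
Reactants: 8 (4S,5R)-1,5-dimethyl-6-methylidene-5-(prop-2-en-1-yl)-4-[2-(triethylsilyloxy)propan-2-yl]cyclohex-1-ene
Product: 10 3-[(1R,6S)-1,3-dimethyl-2-methylidene-6-[2-(triethylsilyloxy)propan-2-yl]cyclohex-3-en-1-yl]propan-1-ol, via alkylborane 9 (not isolated)
Conditions: 9-BBN (1.1 equiv), THF, 0 °C to rt; then NaOH, H2O2, 0 °C
Reagents that add atoms: hydrogen peroxide, OO; 9-borabicyclo[3.3.1]nonane (boron of 9 only), B1C2CCCC1CCC2
Why: Anti-Markovnikov hydroboration–oxidation; the bulky borane takes the unhindered monosubstituted alkene much faster than the conjugated diene, whose terminal carbon is neopentyl-like, and the tertiary silyl ether survives alkaline peroxide.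

Step 7
Reactants: 10 3-[(1R,6S)-1,3-dimethyl-2-methylidene-6-[2-(triethylsilyloxy)propan-2-yl]cyclohex-3-en-1-yl]propan-1-ol
Product: 11 tert-butyldimethylsilyl ether of 10: tert-butyl{3-[(1R,6S)-1,3-dimethyl-2-methylidene-6-[2-(triethylsilyloxy)propan-2-yl]cyclohex-3-en-1-yl]propoxy}dimethylsilane
Conditions: t-BuMe2SiCl, imidazole, DMF, rt
Reagents that add atoms: tert-butyldimethylsilyl chloride, CC(C)(C)[Si](C)(C)Cl
Why: Standard silylation of a primary alcohol; the tert-butyldimethylsilyl group is chosen because it must withstand concentrated hydroxide in step 12.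

Step 8
Reactants: 12 methyl 2,4-dihydroxy-3,6-dimethylbenzoate
Product: 13 methyl 2,4-dihydroxy-3,6-dimethyl-5-nitrobenzoate
Conditions: HNO3 (1.05 equiv), AcOH, 0–10 °C
Reagents that add atoms: nitric acid, O[N+](=O)[O-]
Why: Electrophilic nitration at the only unsubstituted ring carbon, which is ortho to one hydroxyl and para to the other.

Step 9
Reactants: 13 methyl 2,4-dihydroxy-3,6-dimethyl-5-nitrobenzoate
Product: 15 methyl 3-diazo-6-hydroxy-2,5-dimethyl-4-oxocyclohexa-1,5-diene-1-carboxylate, via ammonium chloride 14 (not isolated)
Conditions: H2 (1 atm), Pd/C, MeOH, HCl (1.1 equiv), rt; filter; i-AmONO, 0 °C; NaHCO3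
Reagents that add atoms: isopentyl nitrite, CC(C)CCON=O; hydrogen chloride (chloride of 14 only), Cl
Why: Catalytic hydrogenation of the nitro group and diazotisation of the air-sensitive aminophenol salt without isolation; the ortho-hydroxy diazonium salt loses HCl to the neutral quinone diazide.

Step 10
Reactants: 11 tert-butyldimethylsilyl ether of 10; 15 methyl 3-diazo-6-hydroxy-2,5-dimethyl-4-oxocyclohexa-1,5-diene-1-carboxylate
Product: 16 methyl (2S,5'S,6'R)-6'-[3-(tert-butyldimethylsilyloxy)propyl]-6-hydroxy-2',4,6',7-tetramethyl-5'-[2-(triethylsilyloxy)propan-2-yl]-3H-spiro[1-benzofuran-2,1'-cyclohex-2'-ene]-5-carboxylate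
Conditions: Rh2(OAc)4 (2 mol%), PhF, 70 °C, slow addition of 15 (1.5 equiv)
Reagents that add atoms: none
Why: Rh2(OAc)4 turns 15 into an electrophilic quinoid carbenoid that attacks the terminal diene carbon C11 from the face opposite the axial C10 methyl, and the allyl cation developing at C9 is captured on the same face by the carbonyl oxygen (formal (3+2) annulation of a ketocarbenoid, known for quinone diazides and cyclic 2-diazo-1,3-diones with enol ethers and 1,3-dienes). This sets C9 with oxygen trans to the C10 methyl and restores the benzenoid ring.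

Step 11
Reactants: 16 methyl (2S,5'S,6'R)-6'-[3-(tert-butyldimethylsilyloxy)propyl]-6-hydroxy-2',4,6',7-tetramethyl-5'-[2-(triethylsilyloxy)propan-2-yl]-3H-spiro[1-benzofuran-2,1'-cyclohex-2'-ene]-5-carboxylate
Product: 17 methyl (2S,2'R,3'S,6'R)-2'-[3-(tert-butyldimethylsilyloxy)propyl]-6-hydroxy-2',4,6',7-tetramethyl-3'-[2-(triethylsilyloxy)propan-2-yl]-3H-spiro[1-benzofuran-2,1'-cyclohexane]-5-carboxylate
Conditions: H2 (1 atm), [Ir(cod)(PCy3)(py)]PF6 (10 mol%), CH2Cl2, rt
Reagents that add atoms: none
Why: Homogeneous hydrogenation of a hindered trisubstituted alkene with a cationic iridium catalyst; hydrogen should add on the face that carries the pseudoaxial ether oxygen at C9 (a weak directing group) and is opposite the axial C10 methyl, so the C8 methyl ends cis to the C10 methyl, the less stable arrangement that equilibration could not give.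

Step 12
Reactants: 17 methyl (2S,2'R,3'S,6'R)-2'-[3-(tert-butyldimethylsilyloxy)propyl]-6-hydroxy-2',4,6',7-tetramethyl-3'-[2-(triethylsilyloxy)propan-2-yl]-3H-spiro[1-benzofuran-2,1'-cyclohexane]-5-carboxylate; 18 chloroform
Product: 20 methyl (2S,2'R,3'S,6'R)-2'-[3-(tert-butyldimethylsilyloxy)propyl]-3a-(dichloromethyl)-2',4,6',7-tetramethyl-6-oxo-3'-[2-(triethylsilyloxy)propan-2-yl]-3a,6-dihydro-3H-spiro[1-benzofuran-2,1'-cyclohexane]-5-carboxylate (both C3a epimers), via sodium phenolate 19 (not isolated)
Conditions: CHCl3 (excess), 50% aq. NaOH, BnEt3NCl (10 mol%), 0 °C to rt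
Reagents that add atoms: sodium hydroxide (sodium of 19 only), [Na+].[OH-]
Why: Abnormal Reimer–Tiemann reaction: dichlorocarbene attacks the phenolate at the para carbon C5', which carries C11 and cannot rearomatise, so protonation leaves the 4-(dichloromethyl)cyclohexa-2,5-dienone. The ortho carbons are less accessible (C3' lies between two oxygens, C1' is deactivated by the ester) and the ammonium counter-ion favours para attack; either C5' epimer serves because that centre is planar again after step 13.

Step 13
Reactants: 20 methyl (2S,2'R,3'S,6'R)-2'-[3-(tert-butyldimethylsilyloxy)propyl]-3a-(dichloromethyl)-2',4,6',7-tetramethyl-6-oxo-3'-[2-(triethylsilyloxy)propan-2-yl]-3a,6-dihydro-3H-spiro[1-benzofuran-2,1'-cyclohexane]-5-carboxylate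
Product: 21 methyl (2S,2'R,3'S,6'R)-2'-[3-(tert-butyldimethylsilyloxy)propyl]-2',5,6',8-tetramethyl-7-oxo-3'-[2-(triethylsilyloxy)propan-2-yl]-3,7-dihydrospiro[cyclohepta[b]furan-2,1'-cyclohexane]-6-carboxylate
Conditions: Bu3SnH (1.3 equiv, syringe pump), AIBN (0.2 equiv), i-Pr2NEt (2 equiv), toluene (0.01 M), 90 °C
Reagents that add atoms: none
Why: The tin radical abstracts one chlorine of the CHCl2 group and leaves an α-chloroalkyl radical on the quaternary C5'. This radical closes 3-exo-trig onto C6', the β-carbon of the alkene conjugated to both the ring ketone and the ester, so the resulting radical at C1' is stabilised by two acceptors. β-Scission of the C5'–C6' bond of the cyclopropane then places the CHCl carbon in the ring (a net 1,2-shift of the C6' vinyl carbon of the Dowd–Beckwith type) and leaves an allylic radical at C5'. Loss of a chlorine atom from the neighbouring CHCl carbon gives the aromatic tropone, the chlorine atom carries the chain by taking hydrogen from Bu3SnH, and the amine binds the HCl. The closest known reaction type is the tin hydride ring expansion of 4-alkyl-4-(dihalomethyl)cyclohexa-2,5-dienones from abnormal Reimer–Tiemann reactions to 4-alkyltropones. The seven-membered ring is closed by ring expansion (3-exo cyclisation followed by fragmentation), not by a direct seven-membered closure. No stereocentre is formed and the C5' centre of 20 is destroyed, so both epimers converge. The step needs migration toward C6' and not toward the enol-ether carbon C4', and rearrangement faster than hydrogen transfer: the first is secured by the two acceptors on C1' against the donor oxygen on C4', the second by keeping the stannane concentration low.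

Step 14
Reactants: 21 methyl (2S,2'R,3'S,6'R)-2'-[3-(tert-butyldimethylsilyloxy)propyl]-2',5,6',8-tetramethyl-7-oxo-3'-[2-(triethylsilyloxy)propan-2-yl]-3,7-dihydrospiro[cyclohepta[b]furan-2,1'-cyclohexane]-6-carboxylate
Product: 22 methyl (2S,2'R,3'S,6'R)-3'-(2-hydroxypropan-2-yl)-2'-(3-hydroxypropyl)-2',5,6',8-tetramethyl-7-oxo-3,7-dihydrospiro[cyclohepta[b]furan-2,1'-cyclohexane]-6-carboxylate
Conditions: HF·pyridine, pyridine, THF, 0 °C to rt
Reagents that add atoms: none
Why: Fluoride cleavage of both silyl ethers under buffered conditions that leave the tertiary carbinol, the tropone and its methyl ester untouched.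

Step 15
Reactants: 22 methyl (2S,2'R,3'S,6'R)-3'-(2-hydroxypropan-2-yl)-2'-(3-hydroxypropyl)-2',5,6',8-tetramethyl-7-oxo-3,7-dihydrospiro[cyclohepta[b]furan-2,1'-cyclohexane]-6-carboxylate
Product: 24 3-[(2S,2'R,3'S,6'R)-3'-(2-hydroxypropan-2-yl)-6-(methoxycarbonyl)-2',5,6',8-tetramethyl-7-oxo-3,7-dihydrospiro[cyclohepta[b]furan-2,1'-cyclohexan]-2'-yl]propanoic acid, via aldehyde 23 (not isolated)
Conditions: TEMPO (0.2 equiv), PhI(OAc)2 (2.5 equiv), MeCN–H2O, rt
Reagents that add atoms: water, O
Why: Oxoammonium (TEMPO) oxidation of the primary alcohol through the aldehyde hydrate to the acid; the tertiary alcohol cannot be oxidised and the electron-poor tropone is inert to the oxidant.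

## Compound list

1 | (S)-(+)-carvone, (5S)-2-methyl-5-(prop-1-en-2-yl)cyclohex-2-en-1-one | CC1=CC[C@@H](CC1=O)C(C)=C | starting material
2 | (5S)-5-(2-hydroxypropan-2-yl)-2-methylcyclohex-2-en-1-one | CC1=CC[C@@H](CC1=O)C(C)(C)O | intermediate
3 | (5S)-2-methyl-5-[2-(triethylsilyloxy)propan-2-yl]cyclohex-2-en-1-one | CC1=CC[C@@H](CC1=O)C(C)(C)O[Si](CC)(CC)CC | intermediate
4 | lithium dienolate of 3 (O–C1=C6 and C2=C3) | CC1=CC[C@@H](C=C1O[Li])C(C)(C)O[Si](CC)(CC)CC | intermediate (not isolated)
5 | (5S,6R)-2,6-dimethyl-5-[2-(triethylsilyloxy)propan-2-yl]cyclohex-2-en-1-one (major epimer, methyl trans to the C5 group) | CC1=CC[C@@H]([C@@H](C)C1=O)C(C)(C)O[Si](CC)(CC)CC | intermediate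
6 | lithium enolate of 5 (O–C1=C6, C6 bearing methyl) | CC1=CC[C@@H](C(C)=C1O[Li])C(C)(C)O[Si](CC)(CC)CC | intermediate (not isolated)
7 | (5S,6R)-2,6-dimethyl-6-(prop-2-en-1-yl)-5-[2-(triethylsilyloxy)propan-2-yl]cyclohex-2-en-1-one (methyl cis, allyl trans to the C5 group) | CC1=CC[C@@H]([C@@](C)(CC=C)C1=O)C(C)(C)O[Si](CC)(CC)CC | intermediate
8 | (4S,5R)-1,5-dimethyl-6-methylidene-5-(prop-2-en-1-yl)-4-[2-(triethylsilyloxy)propan-2-yl]cyclohex-1-ene | CC1=CC[C@@H]([C@@](C)(CC=C)C1=C)C(C)(C)O[Si](CC)(CC)CC | intermediate
9 | 9-{3-[(1R,6S)-1,3-dimethyl-2-methylidene-6-[2-(triethylsilyloxy)propan-2-yl]cyclohex-3-en-1-yl]propyl}-9-borabicyclo[3.3.1]nonane | CC1=CC[C@@H]([C@@](C)(CCCB2C3CCCC2CCC3)C1=C)C(C)(C)O[Si](CC)(CC)CC | intermediate (not isolated)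
10 | 3-[(1R,6S)-1,3-dimethyl-2-methylidene-6-[2-(triethylsilyloxy)propan-2-yl]cyclohex-3-en-1-yl]propan-1-ol | CC1=CC[C@@H]([C@@](C)(CCCO)C1=C)C(C)(C)O[Si](CC)(CC)CC | intermediate
11 | tert-butyl{3-[(1R,6S)-1,3-dimethyl-2-methylidene-6-[2-(triethylsilyloxy)propan-2-yl]cyclohex-3-en-1-yl]propoxy}dimethylsilane | CC1=CC[C@@H]([C@@](C)(CCCO[Si](C)(C)C(C)(C)C)C1=C)C(C)(C)O[Si](CC)(CC)CC | intermediate
12 | methyl 2,4-dihydroxy-3,6-dimethylbenzoate | COC(=O)c1c(C)cc(O)c(C)c1O | starting material
13 | methyl 2,4-dihydroxy-3,6-dimethyl-5-nitrobenzoate | COC(=O)c1c(C)c([N+](=O)[O-])c(O)c(C)c1O | intermediate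
14 | methyl 5-amino-2,4-dihydroxy-3,6-dimethylbenzoate hydrochloride | COC(=O)c1c(C)c([NH3+])c(O)c(C)c1O.[Cl-] | intermediate (not isolated)
15 | methyl 3-diazo-6-hydroxy-2,5-dimethyl-4-oxocyclohexa-1,5-diene-1-carboxylate (ortho-quinone diazide) | COC(=O)C1=C(C)C(=[N+]=[N-])C(=O)C(C)=C1O | intermediate
16 | methyl (2S,5'S,6'R)-6'-[3-(tert-butyldimethylsilyloxy)propyl]-6-hydroxy-2',4,6',7-tetramethyl-5'-[2-(triethylsilyloxy)propan-2-yl]-3H-spiro[1-benzofuran-2,1'-cyclohex-2'-ene]-5-carboxylate | COC(=O)c1c(C)c2c(c(C)c1O)O[C@@]1(C2)C(C)=CC[C@H](C(C)(C)O[Si](CC)(CC)CC)[C@@]1(C)CCCO[Si](C)(C)C(C)(C)C | intermediate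
17 | methyl (2S,2'R,3'S,6'R)-2'-[3-(tert-butyldimethylsilyloxy)propyl]-6-hydroxy-2',4,6',7-tetramethyl-3'-[2-(triethylsilyloxy)propan-2-yl]-3H-spiro[1-benzofuran-2,1'-cyclohexane]-5-carboxylate | COC(=O)c1c(C)c2c(c(C)c1O)O[C@@]1(C2)[C@H](C)CC[C@H](C(C)(C)O[Si](CC)(CC)CC)[C@@]1(C)CCCO[Si](C)(C)C(C)(C)C | intermediate
18 | chloroform | ClC(Cl)Cl | starting material
19 | sodium phenolate of 17 | COC(=O)c1c(C)c2c(c(C)c1[O-])O[C@@]1(C2)[C@H](C)CC[C@H](C(C)(C)O[Si](CC)(CC)CC)[C@@]1(C)CCCO[Si](C)(C)C(C)(C)C.[Na+] | intermediate (not isolated)
20 | methyl (2S,2'R,3'S,6'R)-2'-[3-(tert-butyldimethylsilyloxy)propyl]-3a-(dichloromethyl)-2',4,6',7-tetramethyl-6-oxo-3'-[2-(triethylsilyloxy)propan-2-yl]-3a,6-dihydro-3H-spiro[1-benzofuran-2,1'-cyclohexane]-5-carboxylate (both C3a epimers) | COC(=O)C1=C(C)C2(C(Cl)Cl)C(=C(C)C1=O)O[C@@]3(C2)[C@H](C)CC[C@H](C(C)(C)O[Si](CC)(CC)CC)[C@@]3(C)CCCO[Si](C)(C)C(C)(C)C | intermediate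
21 | methyl (2S,2'R,3'S,6'R)-2'-[3-(tert-butyldimethylsilyloxy)propyl]-2',5,6',8-tetramethyl-7-oxo-3'-[2-(triethylsilyloxy)propan-2-yl]-3,7-dihydrospiro[cyclohepta[b]furan-2,1'-cyclohexane]-6-carboxylate | COC(=O)c1c(C)cc2c(c(C)c1=O)O[C@@]1(C2)[C@H](C)CC[C@H](C(C)(C)O[Si](CC)(CC)CC)[C@@]1(C)CCCO[Si](C)(C)C(C)(C)C | intermediate
22 | methyl (2S,2'R,3'S,6'R)-3'-(2-hydroxypropan-2-yl)-2'-(3-hydroxypropyl)-2',5,6',8-tetramethyl-7-oxo-3,7-dihydrospiro[cyclohepta[b]furan-2,1'-cyclohexane]-6-carboxylate | COC(=O)c1c(C)cc2c(c(C)c1=O)O[C@@]1(C2)[C@H](C)CC[C@H](C(C)(C)O)[C@@]1(C)CCCO | intermediate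
23 | methyl (2S,2'R,3'S,6'R)-3'-(2-hydroxypropan-2-yl)-2',5,6',8-tetramethyl-7-oxo-2'-(3-oxopropyl)-3,7-dihydrospiro[cyclohepta[b]furan-2,1'-cyclohexane]-6-carboxylate | COC(=O)c1c(C)cc2c(c(C)c1=O)O[C@@]1(C2)[C@H](C)CC[C@H](C(C)(C)O)[C@@]1(C)CCC=O | intermediate (not isolated)
24 | 3-[(2S,2'R,3'S,6'R)-3'-(2-hydroxypropan-2-yl)-6-(methoxycarbonyl)-2',5,6',8-tetramethyl-7-oxo-3,7-dihydrospiro[cyclohepta[b]furan-2,1'-cyclohexan]-2'-yl]propanoic acid | COC(=O)c1c(C)cc2c(c(C)c1=O)O[C@@]1(C2)[C@H](C)CC[C@H](C(C)(C)O)[C@@]1(C)CCC(=O)O | target

## Step count and risks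

Total step count: 15. Longest linear sequence: 13 (steps 1–7 and 10–15).

**Step 13 (key step).**
- Likely failure: hydrogen transfer from the stannane to the chloromethyl radical before it closes onto C6' (simple reduction), conjugate reduction of the electron-poor C6'=C1' alkene by the tin hydride, or migration toward C4'.
- Fallback: change both the halogen and the chain carrier. Phenol 17 is treated with bromoform under the conditions of step 12 to give the dibromomethyl dienone F1. Its weaker C–Br bonds allow an atom-transfer chain with Bu3SnSnBu3 under irradiation at room temperature with no hydride donor present, so the ring-expanded radical can only lose bromine. The fallback sets out from 17 and returns at 21.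

**Step 10.**
- Likely failure: diversion of the electrophilic carbenoid into O–H insertion with the acidic enol hydroxyl of 15 or the phenol of 16, self-coupling of the diazo compound because the diene terminus is hindered, or incomplete face selection at C9.
- Fallback: a Larock-type heteroannulation that uses no carbenoid. Iodination of 12 (I2, NaHCO3) gives methyl 2,4-dihydroxy-5-iodo-3,6-dimethylbenzoate F2. With Pd(OAc)2, NaHCO3 and n-Bu4NCl in DMF at 80 °C, F2 adds its aryl group to C11 of 11 and the phenoxide closes onto the π-allyl at C9. The configuration at C9 then depends on whether oxygen is delivered from the palladium face or the opposite one and would have to be confirmed before going on. The fallback sets out from 12 and 11 and returns at 16.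

**Step 12.**
- Likely failure: carbene attack at the ortho carbon C3' instead of C5', and attack of hydroxide on 20, which is a doubly activated Michael acceptor and vinylogous ester.
- Fallback: hydroxide-free carbene transfer to a non-coordinated phenolate. Phenol 17 is converted with Bu4NOH into the tetrabutylammonium phenolate F3, dried, and heated with Cl3CCO2Na in 1,2-dimethoxyethane at 80 °C (decarboxylative generation of dichlorocarbene). A free phenolate favours para attack and no hydroxide is present to degrade the product. The fallback sets out from 17 and returns at 20.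

**Step 11.**
- Likely failure: delivery of hydrogen to the face that carries the C10 methyl, giving the equatorial C8 epimer, or no reaction at the hindered alkene.

**Step 4.**
- Likely failure: slow deprotonation of the tertiary C6–H next to the bulky silyloxy-isopropyl group, competing γ-deprotonation, or O-allylation.
- Fallback: build the quaternary centre before the carbinol. Carvone 1 is methylated (LiN(i-Pr)2, MeI) to 6-methylcarvone F4 and allylated (LiN(i-Pr)2, allyl bromide) anti to the small isopropenyl group to 6-allyl-6-methylcarvone F5. The 1,1-disubstituted alkene is then hydrated (Mukaiyama hydration: Co(acac)2, PhSiH3, O2) to carbinol F6, which is silylated with Et3SiOTf. The price is a chemoselective hydration of the isopropenyl group beside the allyl group. The fallback sets out from 1 and returns at 7.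

## Further compounds

F1 | step 13 | methyl (2S,2'R,3'S,6'R)-2'-[3-(tert-butyldimethylsilyloxy)propyl]-3a-(dibromomethyl)-2',4,6',7-tetramethyl-6-oxo-3'-[2-(triethylsilyloxy)propan-2-yl]-3a,6-dihydro-3H-spiro[1-benzofuran-2,1'-cyclohexane]-5-carboxylate | COC(=O)C1=C(C)C2(C(Br)Br)C(=C(C)C1=O)O[C@@]3(C2)[C@H](C)CC[C@H](C(C)(C)O[Si](CC)(CC)CC)[C@@]3(C)CCCO[Si](C)(C)C(C)(C)C
F2 | step 10 | methyl 2,4-dihydroxy-5-iodo-3,6-dimethylbenzoate | COC(=O)c1c(C)c(I)c(O)c(C)c1O
F3 | step 12 | tetrabutylammonium phenolate of 17 | COC(=O)c1c(C)c2c(c(C)c1[O-])O[C@@]1(C2)[C@H](C)CC[C@H](C(C)(C)O[Si](CC)(CC)CC)[C@@]1(C)CCCO[Si](C)(C)C(C)(C)C.CCCC[N+](CCCC)(CCCC)CCCC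
F4 | step 4 | (5S,6R)-2,6-dimethyl-5-(prop-1-en-2-yl)cyclohex-2-en-1-one | CC1=CC[C@@H]([C@@H](C)C1=O)C(C)=C
F5 | step 4 | (5R,6R)-2,6-dimethyl-6-(prop-2-en-1-yl)-5-(prop-1-en-2-yl)cyclohex-2-en-1-one | CC1=CC[C@@H]([C@@](C)(CC=C)C1=O)C(C)=C
F6 | step 4 | (5S,6R)-5-(2-hydroxypropan-2-yl)-2,6-dimethyl-6-(prop-2-en-1-yl)cyclohex-2-en-1-one | CC1=CC[C@@H]([C@@](C)(CC=C)C1=O)C(C)(C)O
A1 | alternative 1 | tert-butyl 3-[1-methyl-2-oxo-6-(prop-1-en-2-yl)cyclohexyl]propanoate (chain trans to isopropenyl) | O=C1CCC[C@H](C(C)=C)[C@@]1(C)CCC(=O)OC(C)(C)C
A2 | alternative 1 | 2-methylcyclohex-2-en-1-one | CC1=CCCCC1=O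
A3 | alternative 1 | isopropenylmagnesium bromide | CC(=C)[Mg]Br
A4 | alternative 1 | tert-butyl acrylate | C=CC(=O)OC(C)(C)C
A5 | alternative 2 | 8-oxabicyclo[3.2.1]oct-6-en-3-one adduct carrying the terpenoid unit as its tertiary trimethylsilyl ether (mixture at the four new ring centres) | C[Si](C)(C)O[C@@]1(CC2=CC3(C)OC2C(C)C(=O)C3C(=O)OC)[C@H](C)CC[C@H](C(C)(C)O[Si](CC)(CC)CC)[C@@]1(C)CCC(=O)OC(C)(C)C
A6 | alternative 2 | 2-methyl-4-(terpenoid-methyl)furan, tertiary trimethylsilyl ether at C9 | C[Si](C)(C)O[C@@]1(Cc2coc(C)c2)[C@H](C)CC[C@H](C(C)(C)O[Si](CC)(CC)CC)[C@@]1(C)CCC(=O)OC(C)(C)C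
A7 | alternative 2 | methyl 2,4-dibromo-3-oxopentanoate | CC(Br)C(=O)C(Br)C(=O)OC
A8 | alternative 3 | dihydrofuran-fused cycloheptadiene cycloadduct (mixture at the three new sp3 ring centres) | COC(=O)C1C(O[Si](C)(C)C(C)(C)C)C(C)=C2O[C@@]3(CC2C=C1C)[C@H](C)CC[C@H](C(C)(C)O[Si](CC)(CC)CC)[C@@]3(C)CCC(=O)OC(C)(C)C
A9 | alternative 3 | tertiary prop-1-ynyl ether at C9 tethered to a 1-methyl-2-(methoxycarbonyl)-3-(tert-butyldimethylsilyloxy)cyclopropyl alkene | CC#CO[C@@]1(CC=CC2(C)C(C(=O)OC)C2O[Si](C)(C)C(C)(C)C)[C@H](C)CC[C@H](C(C)(C)O[Si](CC)(CC)CC)[C@@]1(C)CCC(=O)OC(C)(C)C
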